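**Retrosynthetic overview**

- Numbering: lactone O1, C2 (C=O), C3 (carbinol carbon, hydroxyl O3, vanillyl CH2 = C7'), C4 (veratryl CH2 = C7), C5 (OCH2). The strategy rests on C3 of the γ-lactone ring carrying both O3 and the benzylic carbon C7', the two ends of an ArCH2–O ether bond, so C3 can enter as a carbene between them.
- Trachelogenin 15 ⇐ 14 by hydrogenolysis of three benzylic C–O bonds. 14 ⇐ diazo lactone 9 + symmetrical ether 12 (rhodium carbene, oxonium ylide, [1,2]-Stevens shift: C3–O3 and C3–C7' made together, C3 set anti to C7).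
- 9 ⇐ (R)-lactone 7 by detrifluoroacetylative diazo transfer. 7 ⇐ Evans alkylation of acyl oxazolidinone 4 with tert-butyl bromoacetate (sets C4), reduction and lactonisation. 12 ⇐ Williamson coupling of alcohol 10 with its chloride 11.
- Ring formation: the γ-lactone, the only ring made, closes in step 3; the key step closes no ring.

Key step: step 7

Assumption: 10 is taken as a purchased compound (otherwise two routine steps from vanillin: BnBr/K2CO3, then NaBH4); metal enolates, alkoxides and the rhodium carbene are treated as reactive forms and are not numbered.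
Remark: C4 keeps one spatial arrangement throughout; its descriptor changes from R (7, 8, 9) to S (13, 14, 15) only because C3 gains CIP priority over C5.

**Route**

Step 1
Reactants: 1 3-(3,4-dimethoxyphenyl)propanoic acid; 2 (S)-4-benzyloxazolidin-2-one
Product: 4 (S)-4-benzyl-3-[3-(3,4-dimethoxyphenyl)propanoyl]oxazolidin-2-one, via mixed pivalic anhydride 3 (not isolated)
Conditions: PivCl, Et3N, THF, −20 °C; then 2, LiCl, −20 °C → rt
Reagents that add atoms: none
Why: N-acylation of the oxazolidinone by the mixed pivalic anhydride (LiCl/Et3N protocol) should proceed at the less hindered carbonyl without strong base or an acid chloride.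

Step 2
Reactants: 4 (S)-4-benzyl-3-[3-(3,4-dimethoxyphenyl)propanoyl]oxazolidin-2-one
Product: 5 tert-butyl (3R)-4-[(4S)-4-benzyl-2-oxooxazolidin-3-yl]-3-(3,4-dimethoxybenzyl)-4-oxobutanoate
Conditions: NaHMDS, THF, −78 °C; BrCH2CO2t-Bu, −78 → −40 °C
Reagents that add atoms: tert-butyl bromoacetate, CC(C)(C)OC(=O)CBr
Why: Evans asymmetric alkylation: the chelated (Z)-sodium enolate is alkylated on the face opposite the benzyl group of the auxiliary, which sets the (R) centre that becomes C4 of the lactone.

Step 3
Reactants: 5 tert-butyl (3R)-4-[(4S)-4-benzyl-2-oxooxazolidin-3-yl]-3-(3,4-dimethoxybenzyl)-4-oxobutanoate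
Product: 7 (4R)-4-(3,4-dimethoxybenzyl)oxolan-2-one, via hydroxy tert-butyl ester 6 (not isolated)
Conditions: LiBH4, MeOH (1 equiv), THF, 0 °C; aq. work-up; then p-TsOH·H2O (cat.), CH2Cl2, rt
Reagents that add atoms: none
Why: Chemoselective borohydride reduction of the imide carbonyl removes the auxiliary and spares the tert-butyl ester, and acid-catalysed lactonisation (intramolecular transesterification, 5-exo-trig) of the γ-hydroxy ester closes the lactone without touching the stereocentre.

Step 4
Reactants: 7 (4R)-4-(3,4-dimethoxybenzyl)oxolan-2-one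
Product: 9 (4R)-3-diazo-4-(3,4-dimethoxybenzyl)oxolan-2-one, via 3-trifluoroacetyl lactone 8 (not isolated)
Conditions: LiHMDS, THF, −78 °C; CF3CO2CH2CF3; aq. HCl work-up; then MsN3, Et3N, H2O (1 equiv), MeCN, rt
Reagents that add atoms: methanesulfonyl azide, CS(=O)(=O)N=[N+]=[N-]
Why: Detrifluoroacetylative diazo transfer: Claisen trifluoroacetylation of the lithium enolate activates C3, and sulfonyl azide transfer with loss of the trifluoroacetyl group as the N-acyl sulfonamide should give the α-diazo lactone, C4 being non-enolisable.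

Step 5
Reactants: 10 [4-(benzyloxy)-3-methoxyphenyl]methanol
Product: 11 1-(benzyloxy)-4-(chloromethyl)-2-methoxybenzene
Conditions: SOCl2, CH2Cl2, 0 °C → rt
Reagents that add atoms: thionyl chloride, O=S(Cl)Cl
Why: Chlorodehydroxylation of a benzylic alcohol through its chlorosulfite is routine, and the crude electron-rich benzyl chloride is used at once.

Step 6
Reactants: 10 [4-(benzyloxy)-3-methoxyphenyl]methanol; 11 1-(benzyloxy)-4-(chloromethyl)-2-methoxybenzene
Product: 12 bis[4-(benzyloxy)-3-methoxybenzyl] ether
Conditions: NaH, THF–DMF, 0 °C; then 11, Bu4NI (cat.), rt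
Reagents that add atoms: none
Why: Williamson ether synthesis by SN2 displacement of the benzylic chloride with the sodium alkoxide gives the symmetrical ether and avoids the Friedel–Crafts oligomerisation that acid-mediated self-condensation of such electron-rich benzyl alcohols invites.

Step 7
Reactants: 9 (4R)-3-diazo-4-(3,4-dimethoxybenzyl)oxolan-2-one; 12 bis[4-(benzyloxy)-3-methoxybenzyl] ether
Product: 14 (3S,4S)-3-[4-(benzyloxy)-3-methoxybenzyl]-3-{[4-(benzyloxy)-3-methoxybenzyl]oxy}-4-(3,4-dimethoxybenzyl)oxolan-2-one, via oxonium ylide 13 (not isolated)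
Conditions: 12 (3 equiv, excess recovered), Rh2(O2CCPh3)4 (2 mol %), 4 Å MS, CH2Cl2, −60 °C, 9 added by syringe pump; then → rt
Reagents that add atoms: none
Why: Proposed new method: loss of N2 from 9 gives an electrophilic rhodium carbene at C3 that is trapped by the dialkyl ether oxygen of 12 (its most Lewis-basic site, present in excess) to give ylide 13, a lactone enolate whose O–CH2Ar bond cleaves to a caged 4-alkoxybenzyl/captodative C3 radical pair that recombines at carbon, so C3–O3 and C3–C7' form in one operation and no ring is closed. The closest known reaction types are the [1,2]-Stevens rearrangement of benzylic oxonium ylides generated from metal carbenes and the intermolecular trapping of cyclic α-diazo carbonyl compounds under bulky rhodium carboxylates at low temperature, where capture outruns 1,2-hydride migration; their combination on an α-diazo lactone with an acyclic dibenzylic ether is untested. The one new stereocentre, C3, is set at the recombination: the ylide carbon is planar, the two benzylic groups on oxygen are identical, and the one that migrates should do so on the face anti to the C4 veratryl CH2, which places C7' trans to C7 and O3 cis to it, i.e. (3S,4S). The step needs chemoselectivity for ylide formation over hydride shift from C4, attack on the electron-rich arenes and benzylic C–H insertion, which the bulky carboxylate ligands, the low temperature, the slow addition of 9 and the excess of 12 are meant to secure; C4 is not touched.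

Step 8
Reactants: 14 (3S,4S)-3-[4-(benzyloxy)-3-methoxybenzyl]-3-{[4-(benzyloxy)-3-methoxybenzyl]oxy}-4-(3,4-dimethoxybenzyl)oxolan-2-one
Product: 15 trachelogenin, (3S,4S)-4-(3,4-dimethoxybenzyl)-3-hydroxy-3-(4-hydroxy-3-methoxybenzyl)oxolan-2-one
Conditions: H2 (1 atm), Pd(OH)2/C, EtOAc–EtOH, rt
Reagents that add atoms: none
Why: Heterogeneous hydrogenolysis of benzylic C–O bonds should cleave both aryl benzyl ethers and the O3 benzylic ether in one operation, while the C3–O3 bond (not benzylic), the lactone and both stereocentres stay intact.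

**Compound list**

1 | 3-(3,4-dimethoxyphenyl)propanoic acid | COc1ccc(CCC(=O)O)cc1OC | starting material
2 | (S)-4-benzyloxazolidin-2-one | O=C1N[C@@H](Cc2ccccc2)CO1 | starting material
3 | 3-(3,4-dimethoxyphenyl)propanoic pivalic anhydride | COc1ccc(CCC(=O)OC(=O)C(C)(C)C)cc1OC | intermediate
4 | (S)-4-benzyl-3-[3-(3,4-dimethoxyphenyl)propanoyl]oxazolidin-2-one | COc1ccc(CCC(=O)N2[C@@H](Cc3ccccc3)COC2=O)cc1OC | intermediate
5 | tert-butyl (3R)-4-[(4S)-4-benzyl-2-oxooxazolidin-3-yl]-3-(3,4-dimethoxybenzyl)-4-oxobutanoate | COc1ccc(C[C@H](CC(=O)OC(C)(C)C)C(=O)N2[C@@H](Cc3ccccc3)COC2=O)cc1OC | intermediate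
6 | tert-butyl (3R)-3-(3,4-dimethoxybenzyl)-4-hydroxybutanoate | COc1ccc(C[C@H](CC(=O)OC(C)(C)C)CO)cc1OC | intermediate
7 | (4R)-4-(3,4-dimethoxybenzyl)oxolan-2-one | O=C1OC[C@@H](C1)Cc1ccc(OC)c(OC)c1 | intermediate
8 | (4R)-4-(3,4-dimethoxybenzyl)-3-(trifluoroacetyl)oxolan-2-one (C3 epimers/enol) | O=C1OC[C@H](Cc2ccc(OC)c(OC)c2)C1C(=O)C(F)(F)F | intermediate
9 | (4R)-3-diazo-4-(3,4-dimethoxybenzyl)oxolan-2-one | [N-]=[N+]=C1C(=O)OC[C@@H]1Cc1ccc(OC)c(OC)c1 | intermediate
10 | [4-(benzyloxy)-3-methoxyphenyl]methanol | COc1cc(CO)ccc1OCc1ccccc1 | starting material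
11 | 1-(benzyloxy)-4-(chloromethyl)-2-methoxybenzene | COc1cc(CCl)ccc1OCc1ccccc1 | intermediate
12 | bis[4-(benzyloxy)-3-methoxybenzyl] ether | COc1cc(COCc2ccc(OCc3ccccc3)c(OC)c2)ccc1OCc1ccccc1 | intermediate
13 | oxonium ylide: bis[4-(benzyloxy)-3-methoxybenzyl][(4S)-4-(3,4-dimethoxybenzyl)-2-oxooxolan-3-id-3-yl]oxonium | O=C1OC[C@H](Cc2ccc(OC)c(OC)c2)[C-]1[O+](Cc1ccc(OCc2ccccc2)c(OC)c1)Cc1ccc(OCc2ccccc2)c(OC)c1 | intermediate
14 | (3S,4S)-3-[4-(benzyloxy)-3-methoxybenzyl]-3-{[4-(benzyloxy)-3-methoxybenzyl]oxy}-4-(3,4-dimethoxybenzyl)oxolan-2-one | O=C1OC[C@H](Cc2ccc(OC)c(OC)c2)[C@@]1(OCc1ccc(OCc2ccccc2)c(OC)c1)Cc1ccc(OCc2ccccc2)c(OC)c1 | intermediate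
15 | trachelogenin, (3S,4S)-4-(3,4-dimethoxybenzyl)-3-hydroxy-3-(4-hydroxy-3-methoxybenzyl)oxolan-2-one | COc1cc(C[C@@]2(O)C(=O)OC[C@@H]2Cc2ccc(OC)c(OC)c2)ccc1O | target

**Step count and risks**

Total steps: 8. Longest linear sequence: 6 (steps 1, 2, 3, 4, 7, 8).

Steps most likely to fail:

1. Step 7 (new method). The carbene may be consumed by 1,2-hydride migration from C4, by intramolecular attack on the veratryl ring, or by C–H insertion and arene addition on 12 before the ether oxygen captures it. The ylide may also revert, or recombine with poor facial or site selectivity (at an ortho ring carbon or at the enolate oxygen). Fallback by known chemistry: it sets out from lactone 7. Hydroxylation of its potassium enolate (KHMDS, THF, −78 °C; 2-(phenylsulfonyl)-3-phenyloxaziridine) should give mainly the trans alcohol (3R,4S)-4-(3,4-dimethoxybenzyl)-3-hydroxyoxolan-2-one F1, whose C3 configuration is erased in the next operation. Its dianion (LiHMDS, 2.2 equiv, THF–DMPU, −78 °C) is alkylated at carbon with chloride 11 (NaI), the benzyl group entering anti to the C4 substituent as is established for this lignan class, to give O-benzyl trachelogenin F2. Hydrogenolysis (H2, Pd/C, EtOAc) then comes back to the route at target 15.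

2. Step 8. Hydrogenolysis may stall at the hindered tertiary O3 ether after the phenolic benzyl groups are gone, or the catalyst may be poisoned by residual rhodium or sulfur species. Fallback: from 14, Lewis-acid debenzylation with BCl3 and pentamethylbenzene as cation scavenger (CH2Cl2, −78 °C) ionises all three benzylic C–O bonds without hydrogen or a metal surface and should give target 15 directly; no new intermediate arises.

3. Step 4. C-trifluoroacetylation of the lactone enolate may be incomplete, or the lactone may open during the basic diazo-transfer work-up, so that the diazo lactone is lost. Fallback: from lactone 7, electrophilic azidation of the potassium enolate (KHMDS, THF, −78 °C; 2,4,6-triisopropylbenzenesulfonyl azide; AcOH quench) should give (3R,4R)-3-azido-4-(3,4-dimethoxybenzyl)oxolan-2-one F3. Reduction (H2, Pd/C, EtOAc, HCl) gives (3R,4R)-3-amino-4-(3,4-dimethoxybenzyl)oxolan-2-one F4, handled as its hydrochloride. Diazotisation of this α-amino lactone (isoamyl nitrite, cat. AcOH, CHCl3, reflux) comes back to the route at diazo lactone 9.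

**Further compounds**

F1 | step 7 | (3R,4S)-4-(3,4-dimethoxybenzyl)-3-hydroxyoxolan-2-one | O=C1OC[C@H](Cc2ccc(OC)c(OC)c2)[C@H]1O
F2 | step 7 | O-benzyl trachelogenin, (3S,4S)-3-[4-(benzyloxy)-3-methoxybenzyl]-4-(3,4-dimethoxybenzyl)-3-hydroxyoxolan-2-one | COc1cc(C[C@@]2(O)C(=O)OC[C@@H]2Cc2ccc(OC)c(OC)c2)ccc1OCc1ccccc1
F0 | step 8 | none | none
F3 | step 4 | (3R,4R)-3-azido-4-(3,4-dimethoxybenzyl)oxolan-2-one | O=C1OC[C@H](Cc2ccc(OC)c(OC)c2)[C@H]1N=[N+]=[N-]
F4 | step 4 | (3R,4R)-3-amino-4-(3,4-dimethoxybenzyl)oxolan-2-one | O=C1OC[C@H](Cc2ccc(OC)c(OC)c2)[C@H]1N
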